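Compound numbers refer to the list after the steps. Ring A is numbered C1 (benzylic CH2), C3 (ether oxygen to ring B), C4 (OH), C5 (guanine C8); ring B is C1' (benzylic CH2) and C4' (ether oxygen).

## Analysis of the target

Guanipiperazine A is a 14-membered meta,para-cyclophane: ring A (a 1,3,4,5-tetrasubstituted benzene) and ring B (a para-phenylene) are joined on one side by a diaryl ether oxygen (ring A C3 to ring B C4') and on the other by two benzylic CH2 groups attached to C2 and C5 of a piperazine. Guanine is bound through C8 to ring A C5, so ring A carries in a row the ether oxygen (C3), a free phenol (C4) and the purine (C5). There are two stereocentres, piperazine C2 and C5, both S and cis to each other; they correspond to the α-carbons of two L-tyrosine units whose carboxyl carbons have become ring CH2 groups, and they lie far from every bond made after the piperazine exists. The sensitive functions are the two secondary amines, the electron-rich phenol and above all guanine, which is polar, poorly soluble, full of N–H bonds and a good metal ligand, so it must stay masked and lipophilic until the end. The difficulties are the strained macrocyclic diaryl ether, the hindered aryl–purine bond next to a phenol, and a final product that can only be purified by reverse-phase methods. The plan rests on the sequence C3(O-aryl)–C4(OH)–C5(C8 of guanine) in ring A: the phenol carbon lies between the carbon that must receive the purine and a carbon bearing an inductively withdrawing oxygen. A phenol with a free ortho position is an aryne precursor, and an oxygen next to an aryne decides where a nucleophile adds, so the C4 oxygen can be spent to make the C5–C8 bond and then be put back.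

## Retrosynthetic reasoning

**Protecting groups (26 ⇒ 24 ⇒ 23).** No skeletal bond is cut. The four Boc groups and the SEM group of 24 are acid-labile and leave together in the last step. The O6-benzyl group of 23 is removed one step earlier by hydrogenolysis, while the molecule is still lipophilic and has no free amine to bind the catalyst. The gain is a purine that dissolves in ether solvents and has no N–H, so it can be metalated.

**Ring A C5–C8 and C4–O (23 ⇒ 14 + 17).** Both bonds at the phenol corner of ring A are cut together, which leads back to aryne 20 with its triple bond between C4 and C5. The cut is made here because the purine-bearing carbon and the phenol carbon are neighbours, and phenol 12 becomes the aryne precursor 14 in two steps. A cross-coupling at C5 would also start from iodide 13, but it would need a protecting group on the phenol and would leave that oxygen a spectator. Here the oxygen is first the leaving group and then returns. The forward reaction must add the C8-magnesium compound 18 to C5 only, leave magnesium on C4 (21), and convert that carbon–magnesium bond into C–O through 22. The C3 aryloxy group makes this regiochemistry predictable.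

**C4–O–S and C5–I (14 ⇒ 13 ⇒ 12).** The sulfonate and the iodine are both taken back to phenol 12. In 12 the para position of the phenol is C1 (alkyl) and one ortho position is C3 (O-aryl), so C5 is the only activated free position and iodination needs no directing device.

**Ring A C3–O (12 ⇒ 11 ⇒ 10).** The diaryl ether bond is cut between ring A C3 and oxygen, giving iodide 10 with a free ring B phenol; the forward step is an intramolecular Ullmann etherification followed by removal of the benzyl group of 11. The ring is closed on the bis-carbamate piperazine 10 and not on diketopiperazine 8 for three reasons. The α-hydrogens of 8 are acidic enough to epimerise under hot carbonate. The flat bis-lactam is poorly soluble at high dilution and has little freedom to accommodate the strained ring. In 10 the two cis arms are pushed towards axial positions on one face by allylic 1,3-strain from the N-acyl groups.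

**Piperazine (10 ⇒ 8 ⇒ 6 ⇒ 4 + 5).** Piperazine 10 comes from diketopiperazine 8 by reduction of both lactams (through 9) and N-protection. 8 is cut at its two amide bonds, first to dipeptide 6 and then to acid 4 and amine 5. Both stereocentres are thus bought from the (S)-amino acid pool and never have to be created; the forward steps must only avoid epimerisation.

**Ring A building block (4 ⇒ 2 ⇒ 1).** 4 is the N-Boc, O-benzyl derivative of 1, which already has iodine at the carbon that becomes ring A C3. Benzyl is chosen for the ring A oxygen because it survives peptide coupling, lactam reduction and the Ullmann step and leaves under neutral hydrogenolysis once the iodine is gone.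

**Purine partner (17 ⇒ 16 ⇒ 15).** 17 is 15 with SEM on N9 and two Boc groups on N2. After these two steps C8–H is the only acidic hydrogen.

## Alternatives that were turned down

**Alternative 1:** The disconnection is the bond between ring A C1 and its benzylic CH2. In the forward key step the open-chain N-phthaloyl-L-alanyl-O-(5-iodo-2-methoxyphenyl)-L-tyrosine A2 is treated with Pd(OAc)2 and AgOAc. The alanine methyl group is palladated, with the amide nitrogen and the free carboxylate as directing pair, and is arylated by the iodide in the same molecule to give the macrocyclic acid A1.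
- For it: the diaryl ether is made earlier and intermolecularly, where forcing conditions and excess reagent are allowed. Ring A needs no amino acid of its own, since alanine supplies the stereocentre. As a ring closure that forms a C–C bond it is at least as strong as a macrocyclic Ullmann reaction.
- Against it: A1 is still far from the core. The phthalimide must be removed, the second amide closed to a diketopiperazine inside the 14-membered ring (the most strained and most epimerisable form of this skeleton), both lactams reduced and the methyl ether cleaved with a strong Lewis acid. The hot palladium/silver conditions can diarylate or epimerise. The guanine bond is not addressed at all.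
- Comparison: more steps to a compound no more advanced than 12, and the C5–C8 problem remains. The chosen route offers instead a closure on a flexible, non-epimerisable piperazine and a productive use of the phenol.

**Alternative 2:** The disconnection is ring A itself, at C5–C6 and C2–C3. In A4 the ring B oxygen carries a 4-oxyacetoacetate chain and the other piperazine arm ends in a 2-substituted 3-(dimethylamino)acrolein. Alkoxide condenses the doubly activated methylene with one aldehyde-level carbon and the aryloxy-substituted methylene with the other, with loss of dimethylamine and water, so ring A and the macrocycle close together to the salicylate A3.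
- For it: the three neighbouring substituents of ring A are placed by connectivity, so there is no regiochemical question. On this point the alternative is stronger than an aryne addition, whose outcome rests on an electronic bias. The ester at C5 is a handle for building the imidazole ring of guanine by a Traube-type condensation with a triaminopyrimidinone.
- Against it: the first C–C bond formation is the macrocyclisation, between the ends of two flexible arms under reversible basic conditions where intermolecular condensation competes. The piperazine must be built from one tyrosine and a glutamate-derived residue, with redox adjustment and a Vilsmeier-type formylation beside carbamates. Building guanine from the ester needs a forcing cyclodehydration with a poorly soluble aminopyrimidine on a substrate with Boc groups and a free phenol.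
- Comparison: longer, with the uncertain step early in a long tail. The chosen route gives up regiochemistry by construction but attaches the complete purine in one operation to a macrocycle made by dependable peptide chemistry.

**Alternative 3:** The disconnection is two bonds of ring B, C4'–C3' and C5'–C6'. In A6 a 2-pyrone hangs by its C5 from the CH2 on piperazine C2 and ring A C3 carries an ethynyl ether. On heating, the pyrone adds as diene across the alkyne (oxygen-bearing alkyne carbon to pyrone C3, terminal carbon to pyrone C6) and decarboxylative aromatisation gives ring B and the macrocycle of A5 together.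
- For it: no metal and no base, an irreversible aromatisation as driving force, and the ether oxygen in place before closure. The electron-poor pyrone and electron-rich ynol ether are matched, and their polarity favours the para arrangement the cyclophane needs. As a macrocyclisation concept it is stronger than an Ullmann closure.
- Against it: aryl ethynyl ethers are laborious to make and fragile at the temperatures pyrone cycloadditions need. In a macrocyclic transition state strain, not polarity, may decide the orientation, and the meta mode gives a smaller, wrong cyclophane. The pyrone-bearing half is an unnatural amino acid replacing a chiral-pool tyrosine. A5 has neither guanine nor a handle for it, so demethylation, iodination, sulfonylation and an aryne or coupling step would still follow.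
- Comparison: it answers the macrocycle, which the chosen route solves with shorter known chemistry, and leaves the biaryl bond untouched.

Key step: step 12

Assumption: 3-iodo-L-tyrosine 1, L-tyrosine methyl ester hydrochloride 5 and O6-benzylguanine 15 are taken as commercial; the target is written as its N7-H tautomer, which is the same compound as the N9-H form.

## Route

Step 1
Reactants: 1 3-iodo-L-tyrosine
Product: 2 N-Boc-3-iodo-L-tyrosine
Conditions: Boc2O (1.1 equiv), Et3N, 1,4-dioxane/H2O, 0 °C to rt; aq KHSO4 work-up
Reagents that add atoms: di-tert-butyl dicarbonate, CC(C)(C)OC(=O)OC(=O)OC(C)(C)C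
Why: Carbamate formation at the amine, which is far more nucleophilic than the iodophenol under these conditions; the stereocentre is not involved.

Step 2
Reactants: 2 N-Boc-3-iodo-L-tyrosine
Product: 4 N-Boc-O-benzyl-3-iodo-L-tyrosine, via benzyl ester benzyl ether 3 (not isolated)
Conditions: BnBr (2.3 equiv), K2CO3, DMF, rt; then LiOH·H2O, THF/MeOH/H2O, 0 °C to rt; 1 M HCl to pH 3
Reagents that add atoms: benzyl bromide, BrCc1ccccc1; lithium hydroxide, [Li+].[OH-] (supplies the carboxyl OH oxygen)
Why: Williamson etherification of the phenoxide with concurrent O-alkylation of the carboxylate, then saponification of the benzyl ester only, since the aryl benzyl ether is inert to hydroxide. The urethane on nitrogen prevents oxazolone formation, so the α-centre should be retained.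

Step 3
Reactants: 4 N-Boc-O-benzyl-3-iodo-L-tyrosine; 5 L-tyrosine methyl ester hydrochloride
Product: 6 N-Boc-O-benzyl-3-iodo-L-tyrosyl-L-tyrosine methyl ester
Conditions: EDC·HCl, HOBt, iPr2NEt, DMF, 0 °C to rt
Reagents that add atoms: none
Why: Carbodiimide/HOBt amide coupling; the amine of 5 outcompetes its phenol for the active ester, so the ring B hydroxyl needs no protection, and the carbamate-protected acid does not racemise.

Step 4
Reactants: 6 N-Boc-O-benzyl-3-iodo-L-tyrosyl-L-tyrosine methyl ester
Product: 8 (3S,6S)-3-[4-(benzyloxy)-3-iodobenzyl]-6-(4-hydroxybenzyl)piperazine-2,5-dione, via dipeptide amine formate 7 (not isolated)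
Conditions: HCO2H, rt; evaporate; sec-BuOH/toluene 4:1, reflux
Reagents that add atoms: none
Why: Acidolysis of the Boc group, then intramolecular aminolysis of the methyl ester on heating in a neutral medium (diketopiperazine formation, 6-membered ring). No base is present, so both α-centres should stay S and the cis product should crystallise out.

Step 5
Reactants: 8 (3S,6S)-3-[4-(benzyloxy)-3-iodobenzyl]-6-(4-hydroxybenzyl)piperazine-2,5-dione
Product: 10 di-tert-butyl (2S,5S)-2-[4-(benzyloxy)-3-iodobenzyl]-5-(4-hydroxybenzyl)piperazine-1,4-dicarboxylate, via piperazine dihydrochloride 9 (not isolated)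
Conditions: BH3·THF (10 equiv), THF, reflux; MeOH then 6 M HCl, reflux; evaporate; Boc2O (2.5 equiv), NaHCO3, THF/H2O, rt
Reagents that add atoms: di-tert-butyl dicarbonate, CC(C)(C)OC(=O)OC(=O)OC(C)(C)C
Why: Borane reduces both secondary lactams to amines and, unlike LiAlH4, should leave the aryl iodide and the benzyl ether alone; acidic methanolysis breaks the amine–borane adducts. Under bicarbonate Boc2O acylates the two secondary amines and not the phenol; the former α-carbons are not enolisable during reduction, so both stay S.

Step 6
Reactants: 10 di-tert-butyl (2S,5S)-2-[4-(benzyloxy)-3-iodobenzyl]-5-(4-hydroxybenzyl)piperazine-1,4-dicarboxylate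
Product: 11 Boc2 macrocyclic benzyl ether (14-membered cyclophane: ring A C3–O–ring B C4'; ring A C4 OBn; benzylic CH2 of ring A on C5 and of ring B on C2 of (2S,5S)-1,4-bis(Boc)piperazine)
Conditions: CuI (30 mol%), N,N-dimethylglycine·HCl (60 mol%), Cs2CO3 (3 equiv), 1,4-dioxane, 0.004 M with slow addition of 10, 100 °C
Reagents that add atoms: none
Why: Intramolecular Ullmann diaryl ether synthesis: the monovalent copper phenoxide of ring B reacts with the ring A iodide and closes the 14-membered ring. High dilution disfavours oligomers, the cis arms of the N-acylated piperazine can meet on one face, and there is no acidic C–H to epimerise.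

Step 7
Reactants: 11 Boc2 macrocyclic benzyl ether
Product: 12 Boc2 macrocyclic phenol (as 11 with OH at ring A C4)
Conditions: H2 (1 atm), 10% Pd/C, EtOAc/MeOH, rt
Reagents that add atoms: none
Why: Hydrogenolysis of the aryl benzyl ether; the carbamates and the diaryl ether are inert and no halogen is left in the molecule.

Step 8
Reactants: 12 Boc2 macrocyclic phenol
Product: 13 Boc2 macrocyclic 2-iodophenol (iodine at ring A C5)
Conditions: I2 (1.05 equiv), morpholine (3 equiv), CH2Cl2, 0 °C to rt
Reagents that add atoms: iodine, II
Why: Electrophilic iodination of the phenol by the morpholine–iodine complex. C5 is the only free ortho or para position of the phenol (C1 is alkylated, C3 bears the aryloxy group), and ring B is a much less activated aryl ether.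

Step 9
Reactants: 13 Boc2 macrocyclic 2-iodophenol
Product: 14 Boc2 macrocyclic 2-iodoaryl 4-chlorobenzenesulfonate
Conditions: 4-ClC6H4SO2Cl (1.5 equiv), Et3N, DMAP (0.2 equiv), CH2Cl2, 0 °C to rt
Reagents that add atoms: 4-chlorobenzenesulfonyl chloride, O=S(=O)(Cl)c1ccc(Cl)cc1
Why: DMAP-catalysed O-sulfonylation of the phenol. This arenesulfonate leaves readily from an ortho-magnesiated arene yet resists attack at sulfur by an alkylmagnesium reagent at −78 °C.

Step 10
Reactants: 15 O6-benzylguanine
Product: 16 6-(benzyloxy)-9-{[2-(trimethylsilyl)ethoxy]methyl}-9H-purin-2-amine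
Conditions: NaH (1.1 equiv), DMF, 0 °C; SEMCl (1.05 equiv), 0 °C to rt
Reagents that add atoms: 2-(trimethylsilyl)ethoxymethyl chloride, C[Si](C)(C)CCOCCl
Why: SN2 alkylation of the purine anion; N9 should be favoured because the O6-benzyl group shields N7, and any N7 isomer should be separable by chromatography. The exocyclic amine is too weakly nucleophilic to compete.

Step 11
Reactants: 16 6-(benzyloxy)-9-{[2-(trimethylsilyl)ethoxy]methyl}-9H-purin-2-amine
Product: 17 O6-benzyl-N2,N2-bis(Boc)-9-SEM-guanine
Conditions: Boc2O (3 equiv), DMAP (0.2 equiv), THF, rt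
Reagents that add atoms: di-tert-butyl dicarbonate, CC(C)(C)OC(=O)OC(=O)OC(C)(C)C
Why: DMAP-catalysed double N-acylation of the 2-amino group to the imidodicarbonate. It removes both N–H protons, so C8–H is the only acidic site left, and makes the purine soluble in THF.

Step 12
Reactants: 14 Boc2 macrocyclic 2-iodoaryl 4-chlorobenzenesulfonate; 17 O6-benzyl-N2,N2-bis(Boc)-9-SEM-guanine
Product: 23 fully protected 8-(2-hydroxyaryl)guanine macrocycle (12 carrying at ring A C5 the C8 of O6-benzyl-N2,N2-bis(Boc)-9-SEM-guanine), via purin-8-ylmagnesium chloride 18 (not isolated), via 2-magnesioaryl sulfonate 19 (not isolated), via ring A aryne 20 (not isolated), via biaryl arylmagnesium chloride 21 (not isolated), via dimethyl arylboronate 22 (not isolated)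
Conditions: 17 (3.0 equiv), TMPMgCl·LiCl (2.9 equiv), THF, −20 to 0 °C; separately 14, iPrMgCl·LiCl (1.05 equiv), THF, −78 °C; combine at −78 °C, warm to rt; B(OMe)3 (8 equiv), −78 °C to rt; 30% H2O2, aq NaHCO3, 0 °C
Reagents that add atoms: hydrogen peroxide, OO
Why: TMPMgCl·LiCl removes the only acidic C–H of 17 (C8, between N7 and N9, assisted by the SEM oxygen) to give 18, while iodine–magnesium exchange on 14 at −78 °C gives 19, which on warming expels the arenesulfonate and becomes aryne 20 with its triple bond between ring A C4 and C5. The closest known reaction type is the carbomagnesiation of arynes generated from 2-iodoaryl sulfonates or ortho-dihaloarenes by aryl- and heteroarylmagnesium reagents, with electrophilic capture of the new arylmagnesium. 18 adds through C8 to C5, the aryne carbon remote from the C3 aryloxy group, because the σ-withdrawing oxygen stabilises the carbanion that develops at C4 beside it; C5 is also the less hindered end, flanked only by C6–H. The arylmagnesium 21, held by chelation to purine N7, is borylated by B(OMe)3 to 22, and peroxide oxidises the C–B bond in place, so oxygen returns to C4. No ring is closed and no stereocentre is formed; the piperazine stereocentres are remote and carry no acidic hydrogen. The step needs regioselective addition to the unsymmetrical aryne, which the C3 oxygen secures, and chemoselectivity of the magnesium reagents for C8–H and C–I over the carbamates and the imide, which the hindered amide base, the low temperature and the fast exchange at an iodide ortho to a sulfonate should secure. Keeping TMPMgCl·LiCl slightly below one equivalent relative to 17 and using 18 in excess leaves no magnesium amide to compete for the aryne.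

Step 13
Reactants: 23 fully protected 8-(2-hydroxyaryl)guanine macrocycle
Product: 24 N2,N2-bis(Boc)-9-SEM-guanin-8-yl macrocycle (as 23 with the O6-benzyl group removed; 6-oxo, N1-H)
Conditions: H2 (1 atm), 10% Pd/C, EtOAc/MeOH, rt
Reagents that add atoms: none
Why: Hydrogenolysis of the O6-benzyl group gives the guanine lactam; Boc, SEM, the diaryl ether and the phenol are inert. It is done before the acid step because 23 is lipophilic and has no free amine to bind the catalyst.

Step 14
Reactants: 24 N2,N2-bis(Boc)-9-SEM-guanin-8-yl macrocycle
Product: 26 guanipiperazine A, via N9-hydroxymethyl intermediate 25 (not isolated)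
Conditions: TFA/CH2Cl2 1:1, anisole, rt; evaporate; conc. aq NH3/MeOH, rt; reverse-phase chromatography
Reagents that add atoms: none
Why: Acidolysis removes the four Boc groups (tert-butyl cation loss, decarboxylation) and fragments the SEM group (β-silyl effect) to the N9-hydroxymethyl compound 25; ammonia then releases and traps formaldehyde from this hemiaminal. No stereocentre is touched.

## Compound list

1 | 3-iodo-L-tyrosine | N[C@@H](Cc1ccc(O)c(I)c1)C(=O)O | starting material
2 | N-Boc-3-iodo-L-tyrosine | CC(C)(C)OC(=O)N[C@@H](Cc1ccc(O)c(I)c1)C(=O)O | intermediate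
3 | benzyl N-Boc-O-benzyl-3-iodo-L-tyrosinate | CC(C)(C)OC(=O)N[C@@H](Cc1ccc(OCc2ccccc2)c(I)c1)C(=O)OCc1ccccc1 | intermediate
4 | N-Boc-O-benzyl-3-iodo-L-tyrosine | CC(C)(C)OC(=O)N[C@@H](Cc1ccc(OCc2ccccc2)c(I)c1)C(=O)O | intermediate
5 | L-tyrosine methyl ester hydrochloride | COC(=O)[C@@H](N)Cc1ccc(O)cc1.Cl | starting material
6 | N-Boc-O-benzyl-3-iodo-L-tyrosyl-L-tyrosine methyl ester | CC(C)(C)OC(=O)N[C@@H](Cc1ccc(OCc2ccccc2)c(I)c1)C(=O)N[C@@H](Cc1ccc(O)cc1)C(=O)OC | intermediate
7 | O-benzyl-3-iodo-L-tyrosyl-L-tyrosine methyl ester formate | N[C@@H](Cc1ccc(OCc2ccccc2)c(I)c1)C(=O)N[C@@H](Cc1ccc(O)cc1)C(=O)OC.OC=O | intermediate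
8 | (3S,6S)-3-[4-(benzyloxy)-3-iodobenzyl]-6-(4-hydroxybenzyl)piperazine-2,5-dione | O=C1N[C@@H](Cc2ccc(O)cc2)C(=O)N[C@H]1Cc1ccc(OCc2ccccc2)c(I)c1 | intermediate
9 | (2S,5S)-2-[4-(benzyloxy)-3-iodobenzyl]-5-(4-hydroxybenzyl)piperazine dihydrochloride | Oc1ccc(cc1)C[C@H]1CN[C@H](CN1)Cc1ccc(OCc2ccccc2)c(I)c1.Cl.Cl | intermediate
10 | di-tert-butyl (2S,5S)-2-[4-(benzyloxy)-3-iodobenzyl]-5-(4-hydroxybenzyl)piperazine-1,4-dicarboxylate | Oc1ccc(cc1)C[C@H]1CN(C(=O)OC(C)(C)C)[C@H](CN1C(=O)OC(C)(C)C)Cc1ccc(OCc2ccccc2)c(I)c1 | intermediate
11 | Boc2 macrocyclic benzyl ether | c1cc2cc(c1OCc3ccccc3)Oc3ccc(cc3)C[C@H]3CN(C(=O)OC(C)(C)C)[C@H](CN3C(=O)OC(C)(C)C)C2 | intermediate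
12 | Boc2 macrocyclic phenol | c1cc2cc(c1O)Oc3ccc(cc3)C[C@H]3CN(C(=O)OC(C)(C)C)[C@H](CN3C(=O)OC(C)(C)C)C2 | intermediate
13 | Boc2 macrocyclic 2-iodophenol | Ic1cc2cc(c1O)Oc3ccc(cc3)C[C@H]3CN(C(=O)OC(C)(C)C)[C@H](CN3C(=O)OC(C)(C)C)C2 | intermediate
14 | Boc2 macrocyclic 2-iodoaryl 4-chlorobenzenesulfonate | Ic1cc2cc(c1OS(=O)(=O)c3ccc(Cl)cc3)Oc3ccc(cc3)C[C@H]3CN(C(=O)OC(C)(C)C)[C@H](CN3C(=O)OC(C)(C)C)C2 | intermediate
15 | O6-benzylguanine | Nc1nc(OCc2ccccc2)c2nc[nH]c2n1 | starting material
16 | 6-(benzyloxy)-9-{[2-(trimethylsilyl)ethoxy]methyl}-9H-purin-2-amine | Nc1nc(OCc2ccccc2)c2ncn(COCC[Si](C)(C)C)c2n1 | intermediate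
17 | O6-benzyl-N2,N2-bis(Boc)-9-SEM-guanine | CC(C)(C)OC(=O)N(C(=O)OC(C)(C)C)c1nc(OCc2ccccc2)c2ncn(COCC[Si](C)(C)C)c2n1 | intermediate
18 | purin-8-ylmagnesium chloride of 17 | CC(C)(C)OC(=O)N(C(=O)OC(C)(C)C)c1nc(OCc2ccccc2)c2nc([Mg]Cl)n(COCC[Si](C)(C)C)c2n1 | intermediate
19 | 2-magnesioaryl sulfonate (14 with MgCl in place of I) | Cl[Mg]c1cc2cc(c1OS(=O)(=O)c3ccc(Cl)cc3)Oc3ccc(cc3)C[C@H]3CN(C(=O)OC(C)(C)C)[C@H](CN3C(=O)OC(C)(C)C)C2 | intermediate
20 | ring A aryne (triple bond C4–C5) | C1#CC(Oc3ccc(cc3)C[C@H]3CN(C(=O)OC(C)(C)C)[C@H](CN3C(=O)OC(C)(C)C)C2)=CC2=C1 | intermediate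
21 | biaryl arylmagnesium chloride (purine at C5, MgCl at C4) | CC(C)(C)OC(=O)N(C(=O)OC(C)(C)C)c1nc(OCc2ccccc2)c2nc(-c3cc4cc(c3[Mg]Cl)Oc3ccc(cc3)C[C@H]3CN(C(=O)OC(C)(C)C)[C@H](CN3C(=O)OC(C)(C)C)C4)n(COCC[Si](C)(C)C)c2n1 | intermediate
22 | dimethyl arylboronate (B(OMe)2 at C4) | CC(C)(C)OC(=O)N(C(=O)OC(C)(C)C)c1nc(OCc2ccccc2)c2nc(-c3cc4cc(c3B(OC)OC)Oc3ccc(cc3)C[C@H]3CN(C(=O)OC(C)(C)C)[C@H](CN3C(=O)OC(C)(C)C)C4)n(COCC[Si](C)(C)C)c2n1 | intermediate
23 | fully protected 8-(2-hydroxyaryl)guanine macrocycle | CC(C)(C)OC(=O)N(C(=O)OC(C)(C)C)c1nc(OCc2ccccc2)c2nc(-c3cc4cc(c3O)Oc3ccc(cc3)C[C@H]3CN(C(=O)OC(C)(C)C)[C@H](CN3C(=O)OC(C)(C)C)C4)n(COCC[Si](C)(C)C)c2n1 | intermediate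
24 | N2,N2-bis(Boc)-9-SEM-guanin-8-yl macrocycle | CC(C)(C)OC(=O)N(C(=O)OC(C)(C)C)c1nc2c(nc(-c3cc4cc(c3O)Oc3ccc(cc3)C[C@H]3CN(C(=O)OC(C)(C)C)[C@H](CN3C(=O)OC(C)(C)C)C4)n2COCC[Si](C)(C)C)c(=O)[nH]1 | intermediate
25 | N9-hydroxymethyl guanipiperazine A | Nc1nc2c(nc(-c3cc4cc(c3O)Oc3ccc(cc3)C[C@H]3CN[C@H](CN3)C4)n2CO)c(=O)[nH]1 | intermediate
26 | guanipiperazine A | Nc1nc2nc(-c3cc4cc(c3O)Oc3ccc(cc3)C[C@H]3CN[C@H](CN3)C4)[nH]c2c(=O)[nH]1 | target

## Step count and least certain steps

Total step count: 14. Longest linear sequence: 12 steps (1 to 26 through steps 1–9 and 12–14); the purine branch adds steps 10 and 11.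

**Step 12 (key step).** The aryne may be consumed by other pathways faster than by 18, because a chelated C8-magnesiated purine is a sluggish carbon nucleophile; protonation of 19, addition of tetramethylpiperidine or self-reaction of the aryne can then compete. Acyl transfer from the N2 imide or a piperazine carbamate to an organomagnesium centre becomes possible at the temperature at which 19 eliminates. The doubly ortho-substituted arylmagnesium 21 may be borylated slowly, so protonation on work-up would give the deoxygenated biaryl. Partial loss of regiocontrol would place the purine on C4.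
Fallback (cross-coupling in place of the aryne), setting out from 13 and 17: the phenol of 13 is benzylated (BnBr, K2CO3, DMF) to the 2-iodoaryl benzyl ether F1. 17 is zincated at C8 with TMPZnCl·LiCl to the purin-8-ylzinc chloride F2, which is coupled with F1 under zerovalent palladium catalysis (Pd(dba)2 with tri(2-furyl)phosphine, THF, 50–65 °C; Negishi coupling) to the O-benzyl biaryl F3. Hydrogenolysis (H2, 10% Pd/C) removes both benzyl groups and returns to the route at 24.

**Step 6.** Intermolecular etherification and hydrodeiodination can outrun ring closure, because reaction of copper with an electron-rich ortho-alkoxy aryl iodide is slow and the 14-membered ring is strained.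
Fallback (oxidative instead of reductive-elimination coupling), setting out from 10: Miyaura borylation (B2pin2, PdCl2(dppf), KOAc, 1,4-dioxane, 80 °C) gives the pinacol boronate F4, and NaIO4/NH4OAc in acetone/water gives the boronic acid F5. Chan–Lam–Evans etherification with divalent copper (Cu(OAc)2, pyridine, 4 Å molecular sieves, air, CH2Cl2, high dilution, rt) closes the ring and returns to the route at 11.

**Step 5.** Reduction of the sparingly soluble bis-lactam may stop halfway, and persistent amine–borane adducts may lower recovery of the polar diamine.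
Fallback (piperazine through a single lactam), setting out from 4 and 5: 4 is reduced through its mixed anhydride (iBuOCOCl, N-methylmorpholine; NaBH4) to the N-Boc amino alcohol F6 and oxidised with Dess–Martin periodinane to the N-Boc amino aldehyde F7, used at once. Reductive amination with 5 (NaBH(OAc)3, iPr2NEt) gives the reduced dipeptide F8, and Boc removal and lactamisation (HCO2H; then sec-BuOH/toluene, reflux) give the piperazin-2-one F9. The single, soluble lactam of F9 is reduced with BH3·THF and worked up with HCl, returning to the route at 9.

**Step 14.** Release of the N9-hydroxymethyl group may be incomplete, formaldehyde may transfer to the freshly freed piperazine N–H groups, and tert-butyl cations may alkylate the electron-rich phenol ring.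
Fallback (fluoride before acid), setting out from 24: Bu4NF with ethylenediamine in THF at 60 °C removes the SEM group while both piperazine nitrogens are still carbamates and cannot take up formaldehyde, giving the SEM-free tetra-Boc compound F10. TFA then removes the Boc groups and returns to the route at 26; loss of one N2 Boc group under fluoride would be of no consequence.

## Further compounds

F1 | step 12 | Boc2 macrocyclic 2-iodoaryl benzyl ether | Ic1cc2cc(c1OCc3ccccc3)Oc3ccc(cc3)C[C@H]3CN(C(=O)OC(C)(C)C)[C@H](CN3C(=O)OC(C)(C)C)C2
F2 | step 12 | purin-8-ylzinc chloride of 17 | CC(C)(C)OC(=O)N(C(=O)OC(C)(C)C)c1nc(OCc2ccccc2)c2nc([Zn]Cl)n(COCC[Si](C)(C)C)c2n1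
F3 | step 12 | O-benzyl ether of 23 | CC(C)(C)OC(=O)N(C(=O)OC(C)(C)C)c1nc(OCc2ccccc2)c2nc(-c3cc4cc(c3OCc5ccccc5)Oc5ccc(cc5)C[C@H]5CN(C(=O)OC(C)(C)C)[C@H](CN5C(=O)OC(C)(C)C)C4)n(COCC[Si](C)(C)C)c2n1
F4 | step 6 | pinacol boronate of 10 (Bpin in place of I) | Oc1ccc(cc1)C[C@H]1CN(C(=O)OC(C)(C)C)[C@H](CN1C(=O)OC(C)(C)C)Cc1ccc(OCc2ccccc2)c(c1)B1OC(C)(C)C(C)(C)O1
F5 | step 6 | boronic acid of 10 (B(OH)2 in place of I) | Oc1ccc(cc1)C[C@H]1CN(C(=O)OC(C)(C)C)[C@H](CN1C(=O)OC(C)(C)C)Cc1ccc(OCc2ccccc2)c(c1)B(O)O
F6 | step 5 | (S)-N-Boc-2-amino-3-[4-(benzyloxy)-3-iodophenyl]propan-1-ol | CC(C)(C)OC(=O)N[C@@H](Cc1ccc(OCc2ccccc2)c(I)c1)CO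
F7 | step 5 | (S)-N-Boc-2-amino-3-[4-(benzyloxy)-3-iodophenyl]propanal | CC(C)(C)OC(=O)N[C@@H](Cc1ccc(OCc2ccccc2)c(I)c1)C=O
F8 | step 5 | methyl N-{(S)-2-(Boc-amino)-3-[4-(benzyloxy)-3-iodophenyl]propyl}-L-tyrosinate | CC(C)(C)OC(=O)N[C@@H](Cc1ccc(OCc2ccccc2)c(I)c1)CN[C@@H](Cc1ccc(O)cc1)C(=O)OC
F9 | step 5 | (3S,6S)-6-[4-(benzyloxy)-3-iodobenzyl]-3-(4-hydroxybenzyl)piperazin-2-one | O=C1N[C@@H](Cc2ccc(OCc3ccccc3)c(I)c2)CN[C@H]1Cc1ccc(O)cc1
F10 | step 14 | SEM-free tetra-Boc guanin-8-yl macrocycle | CC(C)(C)OC(=O)N(C(=O)OC(C)(C)C)c1nc2nc(-c3cc4cc(c3O)Oc3ccc(cc3)C[C@H]3CN(C(=O)OC(C)(C)C)[C@H](CN3C(=O)OC(C)(C)C)C4)[nH]c2c(=O)[nH]1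
A1 | alternative 1 | macrocyclic N-phthaloyl dipeptide acid | O=C(O)[C@@H]1Cc2ccc(cc2)Oc2cc(ccc2OC)C[C@H](N2C(=O)c3ccccc3C2=O)C(=O)N1
A2 | alternative 1 | N-phthaloyl-L-alanyl-O-(5-iodo-2-methoxyphenyl)-L-tyrosine | C[C@H](N1C(=O)c2ccccc2C1=O)C(=O)N[C@@H](Cc1ccc(Oc2cc(I)ccc2OC)cc1)C(=O)O
A3 | alternative 2 | Boc2 macrocyclic ethyl salicylate | CCOC(=O)c1cc2cc(c1O)Oc1ccc(cc1)C[C@H]1CN(C(=O)OC(C)(C)C)[C@H](CN1C(=O)OC(C)(C)C)C2
A4 | alternative 2 | ethyl 4-[4-({(2S,5S)-1,4-bis(Boc)-5-[3-(dimethylamino)-2-formylprop-2-enyl]piperazin-2-yl}methyl)phenoxy]-3-oxobutanoate | CCOC(=O)CC(=O)COc1ccc(cc1)C[C@H]1CN(C(=O)OC(C)(C)C)[C@H](CN1C(=O)OC(C)(C)C)CC(C=O)=CN(C)C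
A5 | alternative 3 | Cbz2 O-methyl macrocyclic diaryl ether piperazine | COc1ccc2cc1Oc1ccc(cc1)C[C@H]1CN(C(=O)OCc3ccccc3)[C@H](CN1C(=O)OCc1ccccc1)C2
A6 | alternative 3 | dibenzyl (2S,5S)-2-[3-(ethynyloxy)-4-methoxybenzyl]-5-[(2-oxo-2H-pyran-5-yl)methyl]piperazine-1,4-dicarboxylate | O=c1ccc(co1)C[C@H]1CN(C(=O)OCc2ccccc2)[C@H](CN1C(=O)OCc1ccccc1)Cc1ccc(OC)c(OC#C)c1
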